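**Strategy.** The route rests on cutting the butenolide ring (ring O, C15H2, C14H=C13, lactone carbonyl C16; labdane numbering) into a propargylic C13≡C14–C15 unit and CO2. In one flask, zinc insertion into a 2-alkynyl bromide, SE2′ carboxylation at C13 and CuCl-catalysed 5-endo lactonisation of the resulting 2,3-allenoate forge the C13–C16 and O–C15 bonds, exploiting the fact that this ring is formally an allenyl anion plus CO2. The precursor is a labdane propargylic bromide bearing the C19 methyl ester, a PMB-masked C20 alcohol and the 8(17)-alkene; its decalin comes from an auxiliary-controlled Mn(OAc)3/Cu(OAc)2 polyene bicyclisation.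

Key step: step 16

Remark: terpenoid carbons carry labdane numbers (C1–C20); α and β denote the faces of the trans-decalin in the usual orientation (C20 on the β face).
Assumption: (−)-8-phenylmenthol is taken to induce the (4S,5R,9S,10S) series in step 8, by analogy with related 8-phenylmenthyl 2-methyl-3-oxo esters; were the sense opposite, its enantiomer would be used in the same steps.
Remark: alcohols 4 and 11 are racemic; their stereocentres are destroyed in the sigmatropic steps that follow.

Step 1
Reactants: 1 2-(2-bromoethyl)-2-methyl-1,3-dioxolane; 2 methacrolein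
Product: 4 racemic 2-methyl-5-(2-methyl-1,3-dioxolan-2-yl)pent-1-en-3-ol, via Grignard reagent 3 (not isolated)
Conditions: Mg, THF, 25 °C; then 2, −78 → 0 °C; aq. NH4Cl
Reagents that add atoms: none
Why: Grignard formation and 1,2-addition to the enal should give the allylic alcohol, whose racemic carbinol centre is erased in step 2.

Step 2
Reactants: 4 racemic 2-methyl-5-(2-methyl-1,3-dioxolan-2-yl)pent-1-en-3-ol
Product: 6 (E)-4-methyl-7-(2-methyl-1,3-dioxolan-2-yl)hept-4-enal, via allyl vinyl ether 5 (not isolated)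
Conditions: ethyl vinyl ether, Hg(OAc)2 (cat.), reflux; then PhMe, 150 °C, sealed tube
Reagents that add atoms: ethyl vinyl ether (C=COCC)
Why: Vinyl ether exchange followed by Claisen rearrangement through a chair with the C9 chain equatorial should give the E-trisubstituted C8=C9 alkene and the C5 aldehyde.

Step 3
Reactants: 7 2,3-dibromopropene; 8 4-methoxybenzyl alcohol
Product: 9 2-bromoallyl 4-methoxybenzyl ether
Conditions: NaH, THF, 0 → 25 °C
Reagents that add atoms: none
Why: Williamson ether synthesis at the allylic bromide, the vinylic bromide being inert to SN2 displacement.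

Step 4
Reactants: 9 2-bromoallyl 4-methoxybenzyl ether; 6 (E)-4-methyl-7-(2-methyl-1,3-dioxolan-2-yl)hept-4-enal
Product: 11 racemic (E)-2-[(4-methoxybenzyloxy)methyl]-6-methyl-9-(2-methyl-1,3-dioxolan-2-yl)nona-1,6-dien-3-ol, via vinyllithium 10 (not isolated)
Conditions: t-BuLi (2.1 equiv), Et2O, −78 °C; then 6, −78 °C; aq. NH4Cl
Reagents that add atoms: none
Why: Bromine–lithium exchange and 1,2-addition of the 2-lithioallyl ether to the aldehyde install C1, C10 and the oxygenated C20.

Step 5
Reactants: 11 racemic dienol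
Product: 13 methyl (4Z,8E)-4-[(4-methoxybenzyloxy)methyl]-8-methyl-11-(2-methyl-1,3-dioxolan-2-yl)undeca-4,8-dienoate, via ketene acetal 12 (not isolated)
Conditions: MeC(OMe)3, EtCO2H (cat.), 110 → 140 °C, MeOH distilled off
Reagents that add atoms: trimethyl orthoacetate (CC(OC)(OC)OC)
Why: Johnson–Claisen rearrangement through a chair with the C6 chain equatorial should place C6 trans to the new C1–C2 chain and cis to CH2OPMB, the C5=C10 geometry needed for a trans ring fusion.

Step 6
Reactants: 14 (−)-8-phenylmenthol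
Product: 15 (−)-8-phenylmenthyl propanoate
Conditions: EtCOCl, pyridine, DMAP (cat.), CH2Cl2, 0 → 25 °C
Reagents that add atoms: propanoyl chloride (CCC(=O)Cl)
Why: DMAP-catalysed acylation of the secondary alcohol.

Step 7
Reactants: 15 (−)-8-phenylmenthyl propanoate; 13 methyl dienoate
Product: 16 (−)-8-phenylmenthyl (6Z,10E)-6-[(4-methoxybenzyloxy)methyl]-2,10-dimethyl-13-(2-methyl-1,3-dioxolan-2-yl)-3-oxotrideca-6,10-dienoate (C2 epimers)
Conditions: LiN(i-Pr)2 (2.6 equiv), 15 (2.5 equiv), THF, −78 °C; then 13, −78 → −20 °C; AcOH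
Reagents that add atoms: none
Why: Crossed Claisen condensation, in which the preformed enolate of the bulky ester does not self-condense and acylates on the unhindered methyl ester; the labile α-methyl centre is erased in step 8.

Step 8
Reactants: 16 β-keto ester
Product: 17 (−)-8-phenylmenthyl 20-(4-methoxybenzyloxy)-3-oxo-13,13-(ethylenedioxy)-15,16-dinorlabd-8(17)-en-19-oate (4α-methyl, 4β-ester, 5α-H, 9β side chain, 10β-CH2OPMB)
Conditions: Mn(OAc)3·2H2O (2.2 equiv), Cu(OAc)2·H2O (1 equiv), degassed EtOH, 40 °C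
Reagents that add atoms: none
Why: Oxidative radical polyene cyclisation: trivalent manganese generates the C4 radical, which should close both rings by chair–chair 6-endo/6-endo addition before Cu(OAc)2 oxidises the C8 radical to the exocyclic alkene; the non-chelated radical (ester anti to the ketone) gives the axial ester, the E-type alkenes give the trans fusion and equatorial side chain, and the 8-phenylmenthyl group shields one face to set C4, C5, C9 and C10 in the absolute sense.

Step 9
Reactants: 17 bicyclic keto ester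
Product: 18 20-(4-methoxybenzyloxy)-13,13-(ethylenedioxy)-15,16-dinorlabd-8(17)-ene-3β,19-diol
Conditions: LiAlH4, THF, 0 → 65 °C; aq. NaOH work-up
Reagents that add atoms: none
Why: Hydride reduction, with axial delivery at C3 giving the equatorial 3β-alcohol and reductive cleavage of the hindered ester releasing the auxiliary.

Step 10
Reactants: 18 3β,19-diol
Product: 19 3β,19-cyclic thionocarbonate of 18
Conditions: 1,1′-thiocarbonyldiimidazole, DMAP (cat.), PhMe, 80 °C
Reagents that add atoms: 1,1′-thiocarbonyldiimidazole (S=C(n1ccnc1)n1ccnc1)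
Why: Thioacylation of the gauche 1,3-diol should close the six-membered cyclic thionocarbonate.

Step 11
Reactants: 19 cyclic thionocarbonate
Product: 21 20-(4-methoxybenzyloxy)-13,13-(ethylenedioxy)-15,16-dinorlabd-8(17)-en-19-ol, via tin thiocarbonate 20 (not isolated)
Conditions: Bu3SnH, AIBN (cat.), PhMe, 110 °C; then 2 M NaOH, THF, 25 °C
Reagents that add atoms: none
Why: Barton–McCombie-type deoxygenation of a cyclic thionocarbonate: the ring should fragment at the secondary C3–O bond to the more stable radical, and the remaining primary tin thiocarbonate is hydrolysed on work-up.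

Step 12
Reactants: 21 C19 alcohol
Product: 22 20-(4-methoxybenzyloxy)-13-oxo-15,16-dinorlabd-8(17)-en-19-oic acid
Conditions: CrO3, H2SO4, acetone/H2O, 0 °C
Reagents that add atoms: water (O)
Why: Jones oxidation of the neopentyl alcohol to the acid, the aqueous acid in acetone cleaving the dioxolane at the same time; the exocyclic alkene and the PMB ether should survive at 0 °C.

Step 13
Reactants: 22 keto acid
Product: 23 methyl 20-(4-methoxybenzyloxy)-13-oxo-15,16-dinorlabd-8(17)-en-19-oate
Conditions: MeI, K2CO3, DMF, 25 °C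
Reagents that add atoms: iodomethane (CI)
Why: O-alkylation of the carboxylate (SN2 at methyl) avoids attack at the hindered C19 carbonyl.

Step 14
Reactants: 23 keto methyl ester
Product: 26 methyl 15-hydroxy-20-(4-methoxybenzyloxy)-16-norlabd-8(17)-en-13-yn-19-oate, via enol phosphate 24 (not isolated), via lithium acetylide 25 (not isolated)
Conditions: LiN(i-Pr)2 (1.1 equiv), THF, −78 °C; ClP(O)(OEt)2, −78 → 0 °C; LiN(i-Pr)2 (2.3 equiv), −78 → 0 °C; (CH2O)n, 0 → 25 °C; aq. NH4Cl
Reagents that add atoms: formaldehyde, as paraformaldehyde (C=O)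
Why: Kinetic enolisation at the methyl group, O-phosphorylation and base-induced elimination give the terminal alkyne as its acetylide, which is hydroxymethylated in the same flask; the quaternary C19 ester has no α-hydrogen and is too hindered to react.

Step 15
Reactants: 26 propargylic alcohol
Product: 27 methyl 15-bromo-20-(4-methoxybenzyloxy)-16-norlabd-8(17)-en-13-yn-19-oate
Conditions: CBr4, PPh3, CH2Cl2, 0 °C
Reagents that add atoms: carbon tetrabromide (BrC(Br)(Br)Br)
Why: Appel reaction of the primary propargylic alcohol by SN2 displacement of the oxyphosphonium.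

Step 16
Reactants: 27 propargylic bromide
Product: 30 methyl 20-(4-methoxybenzyloxy)labda-8(17),13-dien-16,15-olid-19-oate, via propargylzinc bromide 28 (not isolated), via allenoic acid 29 (not isolated)
Conditions: Zn dust, LiCl, CO2 (1 atm), DMF, 0 → 25 °C; then AcOH, CuCl (10 mol%), MeOH, 60 °C
Reagents that add atoms: carbon dioxide (O=C=O)
Why: Zinc inserts into the C15–Br bond to give the 2-alkynylzinc 28, whose SE2′ reaction with CO2 through the alkyl-substituted terminus forms the C13–C16 bond and the zinc 2,3-allenoate; after acidification CuCl activates the terminal C14=C15 bond of allenoic acid 29, the carboxyl oxygen adds to C15 and protodemetalation places hydrogen on C14. The closest known reaction types are the zinc-mediated carboxylation of 2-alkynyl bromides to 2,3-allenoic acids and the CuCl- or AgNO3-catalysed cycloisomerisation of 2,3-allenoic acids to butenolides, here run in one flask. The lactone closes in a 5-endo-trig mode at the metal-activated allene terminus. No stereocentre is formed, and the C13=C14 geometry is fixed by the ring. The step needs carboxylation at C13 and not at C15, which the preference of zinc for the primary C15 position and the cyclic SE2′ transition state should secure, and chemoselectivity, which holds because the hindered C19 ester and the ether-masked C20 oxygen are inert to the organozinc.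

Step 17
Reactants: 30 butenolide PMB ether
Product: 31 methyl 20-hydroxylabda-8(17),13-dien-16,15-olid-19-oate
Conditions: DDQ, CH2Cl2/pH 7 buffer, 0 °C
Reagents that add atoms: none
Why: Oxidative PMB cleavage (benzylic hydride abstraction, then hydrolysis) under neutral conditions; 31 is carried on at once, without silica gel chromatography, so that the C20 alcohol does not lactonise onto the C19 ester.

Step 18
Reactants: 31 C20 alcohol
Product: 32 methyl (4S,5R,9S,10S)-20-oxolabda-8(17),13-dien-16,15-olid-19-oate (target)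
Conditions: Dess–Martin periodinane, NaHCO3, CH2Cl2, 0 → 25 °C
Reagents that add atoms: none
Why: Dess–Martin oxidation of the neopentyl alcohol to the non-enolisable C20 aldehyde, leaving the butenolide, the exocyclic alkene and all stereocentres untouched.

**Compound list**

1 | 2-(2-bromoethyl)-2-methyl-1,3-dioxolane | CC1(CCBr)OCCO1 | starting material
2 | methacrolein | CC(=C)C=O | starting material
3 | [2-(2-methyl-1,3-dioxolan-2-yl)ethyl]magnesium bromide | CC1(CC[Mg]Br)OCCO1 | intermediate
4 | racemic 2-methyl-5-(2-methyl-1,3-dioxolan-2-yl)pent-1-en-3-ol | CC(=C)C(O)CCC1(C)OCCO1 | intermediate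
5 | vinyl ether of 4 | CC(=C)C(CCC1(C)OCCO1)OC=C | intermediate
6 | (E)-4-methyl-7-(2-methyl-1,3-dioxolan-2-yl)hept-4-enal | O=CCC/C(C)=C/CCC1(C)OCCO1 | intermediate
7 | 2,3-dibromopropene | C=C(Br)CBr | starting material
8 | 4-methoxybenzyl alcohol | COc1ccc(CO)cc1 | starting material
9 | 2-bromoallyl 4-methoxybenzyl ether | C=C(Br)COCc1ccc(OC)cc1 | intermediate
10 | [3-(4-methoxybenzyloxy)prop-1-en-2-yl]lithium | [Li]C(=C)COCc1ccc(OC)cc1 | intermediate
11 | racemic (E)-2-[(4-methoxybenzyloxy)methyl]-6-methyl-9-(2-methyl-1,3-dioxolan-2-yl)nona-1,6-dien-3-ol | C=C(COCc1ccc(OC)cc1)C(O)CC/C(C)=C/CCC1(C)OCCO1 | intermediate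
12 | mixed methyl ketene acetal of 11 | C=C(OC)OC(CC/C(C)=C/CCC1(C)OCCO1)C(=C)COCc1ccc(OC)cc1 | intermediate
13 | methyl (4Z,8E)-4-[(4-methoxybenzyloxy)methyl]-8-methyl-11-(2-methyl-1,3-dioxolan-2-yl)undeca-4,8-dienoate | COC(=O)CC/C(COCc1ccc(OC)cc1)=C/CC/C(C)=C/CCC1(C)OCCO1 | intermediate
14 | (−)-8-phenylmenthol, (1R,2S,5R) | O[C@@H]1C[C@H](C)CC[C@H]1C(C)(C)c1ccccc1 | starting material
15 | (−)-8-phenylmenthyl propanoate | CCC(=O)O[C@@H]1C[C@H](C)CC[C@H]1C(C)(C)c1ccccc1 | intermediate
16 | (−)-8-phenylmenthyl (6Z,10E)-6-[(4-methoxybenzyloxy)methyl]-2,10-dimethyl-13-(2-methyl-1,3-dioxolan-2-yl)-3-oxotrideca-6,10-dienoate | CC(C(=O)CC/C(COCc1ccc(OC)cc1)=C/CC/C(C)=C/CCC1(C)OCCO1)C(=O)O[C@@H]1C[C@H](C)CC[C@H]1C(C)(C)c1ccccc1 | intermediate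
17 | (−)-8-phenylmenthyl 20-(4-methoxybenzyloxy)-3-oxo-13,13-(ethylenedioxy)-15,16-dinorlabd-8(17)-en-19-oate | C=C1CC[C@@H]2[C@](COCc3ccc(OC)cc3)(CCC(=O)[C@]2(C)C(=O)O[C@@H]3C[C@H](C)CC[C@H]3C(C)(C)c3ccccc3)[C@H]1CCC1(C)OCCO1 | intermediate
18 | 20-(4-methoxybenzyloxy)-13,13-(ethylenedioxy)-15,16-dinorlabd-8(17)-ene-3β,19-diol | C=C1CC[C@@H]2[C@](COCc3ccc(OC)cc3)(CC[C@H](O)[C@]2(C)CO)[C@H]1CCC1(C)OCCO1 | intermediate
19 | 3β,19-cyclic thionocarbonate of 18 | C=C1CC[C@@H]2[C@](COCc3ccc(OC)cc3)(CC[C@H](OC(=S)O3)[C@]2(C)C3)[C@H]1CCC1(C)OCCO1 | intermediate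
20 | O-(C19) S-tributylstannyl thiocarbonate of 21 | C=C1CC[C@@H]2[C@](COCc3ccc(OC)cc3)(CCC[C@]2(C)COC(=O)S[Sn](CCCC)(CCCC)CCCC)[C@H]1CCC1(C)OCCO1 | intermediate
21 | 20-(4-methoxybenzyloxy)-13,13-(ethylenedioxy)-15,16-dinorlabd-8(17)-en-19-ol | C=C1CC[C@@H]2[C@](COCc3ccc(OC)cc3)(CCC[C@]2(C)CO)[C@H]1CCC1(C)OCCO1 | intermediate
22 | 20-(4-methoxybenzyloxy)-13-oxo-15,16-dinorlabd-8(17)-en-19-oic acid | C=C1CC[C@@H]2[C@](COCc3ccc(OC)cc3)(CCC[C@]2(C)C(=O)O)[C@H]1CCC(C)=O | intermediate
23 | methyl 20-(4-methoxybenzyloxy)-13-oxo-15,16-dinorlabd-8(17)-en-19-oate | C=C1CC[C@@H]2[C@](COCc3ccc(OC)cc3)(CCC[C@]2(C)C(=O)OC)[C@H]1CCC(C)=O | intermediate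
24 | 13-enol diethyl phosphate of 23 | C=C1CC[C@@H]2[C@](COCc3ccc(OC)cc3)(CCC[C@]2(C)C(=O)OC)[C@H]1CCC(=C)OP(=O)(OCC)OCC | intermediate
25 | lithium acetylide (C13≡C14–Li) from 24 | C=C1CC[C@@H]2[C@](COCc3ccc(OC)cc3)(CCC[C@]2(C)C(=O)OC)[C@H]1CCC#C[Li] | intermediate
26 | methyl 15-hydroxy-20-(4-methoxybenzyloxy)-16-norlabd-8(17)-en-13-yn-19-oate | C=C1CC[C@@H]2[C@](COCc3ccc(OC)cc3)(CCC[C@]2(C)C(=O)OC)[C@H]1CCC#CCO | intermediate
27 | methyl 15-bromo-20-(4-methoxybenzyloxy)-16-norlabd-8(17)-en-13-yn-19-oate | C=C1CC[C@@H]2[C@](COCc3ccc(OC)cc3)(CCC[C@]2(C)C(=O)OC)[C@H]1CCC#CCBr | intermediate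
28 | propargylic zinc bromide from 27 (C15–ZnBr) | C=C1CC[C@@H]2[C@](COCc3ccc(OC)cc3)(CCC[C@]2(C)C(=O)OC)[C@H]1CCC#CC[Zn]Br | intermediate
29 | 19-methoxy-20-(4-methoxybenzyloxy)-19-oxolabda-8(17),13,14-trien-16-oic acid (2,3-allenoic acid) | C=C1CC[C@@H]2[C@](COCc3ccc(OC)cc3)(CCC[C@]2(C)C(=O)OC)[C@H]1CCC(=C=C)C(=O)O | intermediate
30 | methyl 20-(4-methoxybenzyloxy)labda-8(17),13-dien-16,15-olid-19-oate | C=C1CC[C@@H]2[C@](COCc3ccc(OC)cc3)(CCC[C@]2(C)C(=O)OC)[C@H]1CCC1=CCOC1=O | intermediate
31 | methyl 20-hydroxylabda-8(17),13-dien-16,15-olid-19-oate | C=C1CC[C@@H]2[C@](CO)(CCC[C@]2(C)C(=O)OC)[C@H]1CCC1=CCOC1=O | intermediate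
32 | methyl (4S,5R,9S,10S)-20-oxolabda-8(17),13-dien-16,15-olid-19-oate | C=C1CC[C@@H]2[C@](C=O)(CCC[C@]2(C)C(=O)OC)[C@H]1CCC1=CCOC1=O | target

**Step count.** Total: 18 steps. Longest linear sequence: 16 steps (steps 1, 2, 4, 5 and 7–18; steps 3 and 6 are side branches).

**Steps most likely to fail**

Step 16. The organozinc may be carboxylated at C15 rather than C13 (giving the 3-alkynoic acid), or be protonated before it captures CO2. The fallback uses known chemistry and sets out from propargylic alcohol 26. Acylation with ClCO2Me and pyridine should give the propargylic methyl carbonate F1. Decarboxylative carbonylation under zerovalent palladium (Pd(OAc)2, PPh3, CO, MeOH, 50 °C) should give the methyl 2,3-allenoate F2. LiOH in THF/H2O at 0 °C should cleave this unhindered ester, and not the C19 ester, to give allenoic acid 29, now isolated. AgNO3 (cat.) in acetone then cyclises 29 to 30, where the route is rejoined.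

Step 8. Face discrimination by the auxiliary may be poor, and the oxidative termination may be unselective, giving endocyclic alkene isomers. The fallback separates ring formation from alkene formation and sets out from 16. Selenenylation (NaH, PhSeCl, THF, 0 °C) should give the α-phenylseleno β-keto ester F3. Photolysis (hν, PhH, 25 °C) should bring about phenylseleno group-transfer tandem cyclisation to the C8 selenide F4. Oxidation with H2O2 and pyridine in CH2Cl2 at 0 °C, followed by selenoxide syn-elimination towards the methyl group, returns 17.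

Step 7. Proton transfer between the ester enolate and 13 may lead to self-condensation and low conversion. The fallback replaces the acylation by an aldol–oxidation sequence and sets out from 13. Reduction with i-Bu2AlH in CH2Cl2 at −78 °C should give aldehyde F5. Addition of the lithium enolate of 15 (LiN(i-Pr)2, THF, −78 °C) should give β-hydroxy ester F6 as a mixture of diastereomers. Dess–Martin oxidation returns 16.

Further compounds
F1 | step 16 | methyl carbonate of propargylic alcohol 26 | C=C1CC[C@@H]2[C@](COCc3ccc(OC)cc3)(CCC[C@]2(C)C(=O)OC)[C@H]1CCC#CCOC(=O)OC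
F2 | step 16 | methyl ester of allenoic acid 29 | C=C1CC[C@@H]2[C@](COCc3ccc(OC)cc3)(CCC[C@]2(C)C(=O)OC)[C@H]1CCC(=C=C)C(=O)OC
F3 | step 8 | 2-(phenylseleno) derivative of β-keto ester 16 | CC([Se]c1ccccc1)(C(=O)CC/C(COCc1ccc(OC)cc1)=C/CC/C(C)=C/CCC1(C)OCCO1)C(=O)O[C@@H]1C[C@H](C)CC[C@H]1C(C)(C)c1ccccc1
F4 | step 8 | 8-(phenylseleno)-8-methyl analogue of 17 (C8 selenide, saturated at C8–C17) | CC1([Se]c3ccccc3)CC[C@@H]2[C@](COCc3ccc(OC)cc3)(CCC(=O)[C@]2(C)C(=O)O[C@@H]3C[C@H](C)CC[C@H]3C(C)(C)c3ccccc3)[C@H]1CCC1(C)OCCO1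
F5 | step 7 | (4Z,8E)-4-[(4-methoxybenzyloxy)methyl]-8-methyl-11-(2-methyl-1,3-dioxolan-2-yl)undeca-4,8-dienal | O=CCC/C(COCc1ccc(OC)cc1)=C/CC/C(C)=C/CCC1(C)OCCO1
F6 | step 7 | 3-hydroxy analogue of β-keto ester 16 (aldol adduct) | CC(C(O)CC/C(COCc1ccc(OC)cc1)=C/CC/C(C)=C/CCC1(C)OCCO1)C(=O)O[C@@H]1C[C@H](C)CC[C@H]1C(C)(C)c1ccccc1
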